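The pyrazinone is traced back to an N-(2-azidopropanoyl) amino ester and the oxindole to a 4-aryl pyroglutamate: oxindole C3, the bridging CH2 and pyrazinone C6 and C5 are C4, C3, C2 and the ester carbon of L-pyroglutamate, and the lactam carbonyl is the future oxindole C2. Reduction of the nitro group in methyl (2S,4S)-1-Boc-4-(2-nitro-3-prenylphenyl)-5-oxopyrrolidine-2-carboxylate frees an aniline that acylates itself on this carbonyl, so one operation closes the oxindole ring (N1–C2), opens the pyrrolidinone to the Boc-protected amino ester and transfers C4 unchanged into C3. The precursor is assembled by SNAr arylation of the pyroglutamate enolate followed by prenylation.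

Key step: step 3

Remark: 2-azidopropanoic acid is used as the racemate, because its stereocentre becomes the sp2 carbon C3 of the pyrazinone in step 8, so 14–16 are mixtures of epimers at that carbon only; the trans lactam 6 is assumed to be the more stable C4 epimer. (Prenyl = 3-methylbut-2-en-1-yl.)

**Step 1**
Reactants: 1 methyl N-Boc-L-pyroglutamate; 2 1-bromo-3-fluoro-2-nitrobenzene
Product: 6 methyl (2S,4S)-1-Boc-4-(3-bromo-2-nitrophenyl)-5-oxopyrrolidine-2-carboxylate, via lithium enolate 3 (not isolated), via aryl lithium enolate 4 (not isolated), via cis lactam 5 (not isolated)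
Conditions: 1 (2.1 equiv), LiN(SiMe3)2 (2.05 equiv), THF, −78 °C; 2 (1.0 equiv), −78 → −40 °C; AcOH, −78 °C; crude in toluene, DBU (10 mol %), 0 °C → rt; crystallisation or chromatography, cis-rich mother liquor re-equilibrated
Reagents that add atoms: none
Why: Nucleophilic aromatic substitution (addition–elimination through a Meisenheimer adduct) of enolate 3 at the C–F carbon ortho to the nitro group, where fluoride leaves far faster than bromide, gives the arylated lactam, which the second equivalent of enolate converts into 4; acetic acid should protonate 4 mainly anti to the C2 ester (cis lactam 5), and catalytic DBU then epimerises only the acidic C4–H towards the trans (4S) lactam 6, in which the aryl group is pseudoequatorial while the ester stays pseudoaxial to avoid allylic 1,3-strain with N-Boc, so C4 is set under thermodynamic control by C2.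

**Step 2**
Reactants: 6 methyl (2S,4S)-1-Boc-4-(3-bromo-2-nitrophenyl)-5-oxopyrrolidine-2-carboxylate; 7 tributyl(3-methylbut-2-en-1-yl)stannane
Product: 8 methyl (2S,4S)-1-Boc-4-(2-nitro-3-prenylphenyl)-5-oxopyrrolidine-2-carboxylate
Conditions: Pd(PPh3)4 (5 mol %), degassed toluene, 100 °C
Reagents that add atoms: none
Why: Stille coupling, in which oxidative addition into the nitro-activated C–Br bond, transfer of the prenyl group from tin and reductive elimination at the unsubstituted terminus of the allylpalladium intermediate should give the linear prenyl arene under neutral conditions that leave the N-Boc lactam and the C4–H untouched; prenylating after the SNAr step means that no nitro-activated benzylic, allylic CH2 is exposed to the enolate or to DBU.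

**Step 3**
Reactants: 8 methyl (2S,4S)-1-Boc-4-(2-nitro-3-prenylphenyl)-5-oxopyrrolidine-2-carboxylate
Product: 10 methyl (S)-2-(Boc-amino)-3-[(S)-2-oxo-7-prenylindolin-3-yl]propanoate, via aniline lactam 9 (not isolated)
Conditions: Zn dust (10 equiv), AcOH/THF (1:3), 0 °C → rt, then 45 °C
Reagents that add atoms: none
Why: Zinc in acetic acid reduces the nitro group through the nitroso and hydroxylamine stages to aniline 9, whose nitrogen adds to the N-Boc-activated lactam carbonyl C5; the tetrahedral intermediate collapses by cleaving the C5–N bond and expelling the carbamate nitrogen, so one five-membered lactam is exchanged for another (reductive lactamisation of a 2-nitroarylacetic acid derivative combined with ring-opening transamidation of an N-acyl lactam, both known reaction types). The oxindole ring closes in 5-exo-trig mode by formation of N1–C2. No stereocentre is created: C4 of the lactam is not deprotonated in the acidic medium and becomes C3 (S) of the oxindole, while C2 becomes the α-carbon of the Boc-amino ester unchanged. The step needs chemoselectivity for the ring carbonyl over the methyl ester and the Boc carbonyl, which the five-membered transition state and the imide-type activation of that carbonyl provide, and complete reduction to the aniline before closure, which excess zinc in acid should secure against the N-hydroxy oxindole. The prenyl alkene, the carbamate and the ester are inert to zinc in acetic acid, and the absence of base protects the new C3–H.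

**Step 4**
Reactants: 10 methyl (S)-2-(Boc-amino)-3-[(S)-2-oxo-7-prenylindolin-3-yl]propanoate
Product: 11 methyl (S)-2-amino-3-[(S)-2-oxo-7-prenylindolin-3-yl]propanoate hydrochloride
Conditions: HCl (4 M in 1,4-dioxane), 0 °C → rt; evaporation, salt used directly
Reagents that add atoms: hydrogen chloride, SMILES Cl
Why: Acidolysis of the tert-butyl carbamate (loss of the tert-butyl cation as 2-methylpropene, then decarboxylation) by ether-complexed HCl, which at this temperature should not add to the trisubstituted alkene at a competitive rate; keeping the amine as its hydrochloride blocks both its 5-exo attack on the oxindole carbonyl, which would reverse the ring switch, and base-mediated epimerisation at C3.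

**Step 5**
Reactants: 12 2-bromopropanoic acid (racemic)
Product: 13 2-azidopropanoic acid (racemic)
Conditions: NaN3 (2 equiv), H2O, rt; HCl (aq) to pH 2 at 0 °C, extraction into Et2O, kept as a solution
Reagents that add atoms: sodium azide, SMILES [Na+].[N-]=[N+]=[N-]
Why: SN2 displacement of the carbonyl-activated secondary bromide by azide; the acid is handled in solution because of its low carbon-to-nitrogen ratio.

**Step 6**
Reactants: 11 methyl (S)-2-amino-3-[(S)-2-oxo-7-prenylindolin-3-yl]propanoate hydrochloride; 13 2-azidopropanoic acid
Product: 14 methyl (2S)-2-(2-azidopropanamido)-3-[(3S)-2-oxo-7-prenylindolin-3-yl]propanoate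
Conditions: 13 (1.2 equiv), EDC·HCl (1.2 equiv), HOBt (1.2 equiv), CH2Cl2, 0 °C, 15 min; then 11 and N-methylmorpholine (1.0 equiv, added last), 0 °C → rt
Reagents that add atoms: none
Why: Carbodiimide amide coupling through the HOBt active ester; the ammonium salt is neutralised by one equivalent of a weak tertiary amine only in the presence of the active ester, so that acylation should outrun the intramolecular transamidation of the free amine and the oxindole C3–H meets no strong base.

**Step 7**
Reactants: 14 methyl (2S)-2-(2-azidopropanamido)-3-[(3S)-2-oxo-7-prenylindolin-3-yl]propanoate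
Product: 16 (6S)-5-methoxy-3-methyl-6-{[(3S)-2-oxo-7-prenylindolin-3-yl]methyl}-3,6-dihydropyrazin-2(1H)-one, via iminophosphorane 15 (not isolated)
Conditions: PBu3 (1.1 equiv), dry toluene, 4 Å molecular sieves, rt (N2 evolution), then 70 °C
Reagents that add atoms: none
Why: Staudinger reaction of the azide gives iminophosphorane 15, whose nitrogen adds to the α-amido ester carbonyl in a six-membered intramolecular aza-Wittig reaction that expels Bu3P=O and keeps the methoxy group as the lactim ether, so the position of OMe is fixed by construction; the dry, non-polar medium prevents hydrolysis to the amine (which would lactamise with loss of methanol) and disfavours proton transfer from the oxindole C3–H to the basic P=N nitrogen.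

**Step 8**
Reactants: 16 (6S)-5-methoxy-3-methyl-6-{[(3S)-2-oxo-7-prenylindolin-3-yl]methyl}-3,6-dihydropyrazin-2(1H)-one
Product: 17 Astepyrazinol B
Conditions: DDQ (1.05 equiv), CH2Cl2, 0 °C → rt
Reagents that add atoms: none
Why: DDQ dehydrogenation (hydride abstraction next to ring nitrogen, then proton loss) driven by aromatisation to the 2(1H)-pyrazinone, which removes both sp3 centres of the six-membered ring and leaves oxindole C3 (S) as the only stereocentre; one equivalent at low temperature should be consumed by the dihydropyrazinone before the prenyl CH2 or the oxindole C3–H can react.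

**Compound list**
1 | methyl N-Boc-L-pyroglutamate (1-tert-butyl 2-methyl (2S)-5-oxopyrrolidine-1,2-dicarboxylate) | COC(=O)[C@@H]1CCC(=O)N1C(=O)OC(C)(C)C | starting material
2 | 1-bromo-3-fluoro-2-nitrobenzene | O=[N+]([O-])c1c(F)cccc1Br | starting material
3 | lithium (5S)-1-Boc-5-(methoxycarbonyl)-4,5-dihydro-1H-pyrrol-2-olate (lithium enolate of 1) | COC(=O)[C@@H]1CC=C(O[Li])N1C(=O)OC(C)(C)C | intermediate
4 | lithium (5S)-3-(3-bromo-2-nitrophenyl)-1-Boc-5-(methoxycarbonyl)-4,5-dihydro-1H-pyrrol-2-olate (enolate of the arylated lactam) | COC(=O)[C@@H]1CC(c2cccc(Br)c2[N+](=O)[O-])=C(O[Li])N1C(=O)OC(C)(C)C | intermediate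
5 | methyl (2S,4R)-1-Boc-4-(3-bromo-2-nitrophenyl)-5-oxopyrrolidine-2-carboxylate (cis) | COC(=O)[C@@H]1C[C@H](c2cccc(Br)c2[N+](=O)[O-])C(=O)N1C(=O)OC(C)(C)C | intermediate
6 | methyl (2S,4S)-1-Boc-4-(3-bromo-2-nitrophenyl)-5-oxopyrrolidine-2-carboxylate (trans) | COC(=O)[C@@H]1C[C@@H](c2cccc(Br)c2[N+](=O)[O-])C(=O)N1C(=O)OC(C)(C)C | intermediate
7 | tributyl(3-methylbut-2-en-1-yl)stannane | CCCC[Sn](CCCC)(CCCC)CC=C(C)C | starting material
8 | methyl (2S,4S)-1-Boc-4-(2-nitro-3-prenylphenyl)-5-oxopyrrolidine-2-carboxylate | COC(=O)[C@@H]1C[C@@H](c2cccc(CC=C(C)C)c2[N+](=O)[O-])C(=O)N1C(=O)OC(C)(C)C | intermediate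
9 | methyl (2S,4S)-4-(2-amino-3-prenylphenyl)-1-Boc-5-oxopyrrolidine-2-carboxylate | COC(=O)[C@@H]1C[C@@H](c2cccc(CC=C(C)C)c2N)C(=O)N1C(=O)OC(C)(C)C | intermediate
10 | methyl (S)-2-(Boc-amino)-3-[(S)-2-oxo-7-prenylindolin-3-yl]propanoate | COC(=O)[C@@H](NC(=O)OC(C)(C)C)C[C@@H]1C(=O)Nc2c(CC=C(C)C)cccc21 | intermediate
11 | methyl (S)-2-amino-3-[(S)-2-oxo-7-prenylindolin-3-yl]propanoate hydrochloride | COC(=O)[C@@H](N)C[C@@H]1C(=O)Nc2c(CC=C(C)C)cccc21.Cl | intermediate
12 | 2-bromopropanoic acid (racemic) | CC(Br)C(=O)O | starting material
13 | 2-azidopropanoic acid (racemic) | CC(N=[N+]=[N-])C(=O)O | intermediate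
14 | methyl (2S)-2-(2-azidopropanamido)-3-[(3S)-2-oxo-7-prenylindolin-3-yl]propanoate (both epimers at the azide-bearing carbon) | COC(=O)[C@@H](NC(=O)C(C)N=[N+]=[N-])C[C@@H]1C(=O)Nc2c(CC=C(C)C)cccc21 | intermediate
15 | tributyliminophosphorane of 14 (N=PBu3 in place of N3) | COC(=O)[C@@H](NC(=O)C(C)N=P(CCCC)(CCCC)CCCC)C[C@@H]1C(=O)Nc2c(CC=C(C)C)cccc21 | intermediate
16 | (6S)-5-methoxy-3-methyl-6-{[(3S)-2-oxo-7-prenylindolin-3-yl]methyl}-3,6-dihydropyrazin-2(1H)-one (both epimers at C3) | COC1=NC(C)C(=O)N[C@H]1C[C@@H]1C(=O)Nc2c(CC=C(C)C)cccc21 | intermediate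
17 | Astepyrazinol B, 5-methoxy-3-methyl-6-{[(3S)-2-oxo-7-prenylindolin-3-yl]methyl}pyrazin-2(1H)-one | COc1nc(C)c(=O)[nH]c1C[C@@H]1C(=O)Nc2c(CC=C(C)C)cccc21 | target

Total step count: 8 (steps 1–4 and 6–8 in line, step 5 on the side). Longest linear sequence: 7 steps.

Steps most likely to fail:

Step 1. Protonation of enolate 4 is kinetically anti to the ester, and the thermodynamic bias towards the trans epimer may be too small, so that equilibration stalls at a cis-rich mixture (poor stereocontrol at C4). Fallback: the stereochemical decision is moved behind the ring switch. It sets out from cis lactam 5, which is isolated and taken through the Stille coupling of step 2 to methyl (2S,4R)-1-Boc-4-(2-nitro-3-prenylphenyl)-5-oxopyrrolidine-2-carboxylate F1. The Zn/AcOH reduction of step 3 then leads, via the cis aniline lactam F2, to methyl (S)-2-(Boc-amino)-3-[(R)-2-oxo-7-prenylindolin-3-yl]propanoate F3. F3 and 10 differ only at the acidic oxindole C3–H; DBU (10 mol %) in CH2Cl2 should interconvert them without touching the carbamate-bearing α-carbon. The diastereomers are separated by chromatography and F3 is recycled, so the fallback comes back to the route at 10.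

Step 3. The aryl hydroxylamine formed on the way to the aniline may close onto the activated lactam before it is reduced further (interception at the wrong oxidation level), giving a cyclic hydroxamic acid that zinc reduces only slowly. Fallback: the hydroxylamine is made the intended nucleophile. From 8, Zn/NH4Cl in THF/H2O at 0 °C should stop at the hydroxylamine lactam methyl (2S,4S)-1-Boc-4-[2-(hydroxyamino)-3-prenylphenyl]-5-oxopyrrolidine-2-carboxylate F4. F4 should undergo the same ring switch to the N-hydroxy oxindole methyl (S)-2-(Boc-amino)-3-[(S)-1-hydroxy-2-oxo-7-prenylindolin-3-yl]propanoate F5. N–O cleavage with aqueous TiCl3 buffered with NH4OAc (MeOH, rt) then gives 10, where the route is rejoined.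

Step 2. The prenyl group may be transferred through its substituted terminus, or the double bond may migrate in the allylpalladium intermediate (loss of regiocontrol in the coupling). Fallback: from 6, Stille coupling with allyltributylstannane (Pd(PPh3)4, toluene, 100 °C), which is regiochemically unambiguous, should give methyl (2S,4S)-4-(3-allyl-2-nitrophenyl)-1-Boc-5-oxopyrrolidine-2-carboxylate F6. Cross-metathesis of F6 with excess 2-methylbut-2-ene and second-generation Grubbs catalyst (CH2Cl2, 40 °C) then installs the trisubstituted alkene and returns to the route at 8.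

Steps 7 and 8 rest on the known behaviour of α-azidoacyl amino esters and of dihydropyrazinone lactim ethers and are ranked below these three.

**Further compounds**
F1 | step 1 | methyl (2S,4R)-1-Boc-4-(2-nitro-3-prenylphenyl)-5-oxopyrrolidine-2-carboxylate | COC(=O)[C@@H]1C[C@H](c2cccc(CC=C(C)C)c2[N+](=O)[O-])C(=O)N1C(=O)OC(C)(C)C
F2 | step 1 | methyl (2S,4R)-4-(2-amino-3-prenylphenyl)-1-Boc-5-oxopyrrolidine-2-carboxylate | COC(=O)[C@@H]1C[C@H](c2cccc(CC=C(C)C)c2N)C(=O)N1C(=O)OC(C)(C)C
F3 | step 1 | methyl (S)-2-(Boc-amino)-3-[(R)-2-oxo-7-prenylindolin-3-yl]propanoate | COC(=O)[C@@H](NC(=O)OC(C)(C)C)C[C@H]1C(=O)Nc2c(CC=C(C)C)cccc21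
F4 | step 3 | methyl (2S,4S)-1-Boc-4-[2-(hydroxyamino)-3-prenylphenyl]-5-oxopyrrolidine-2-carboxylate | COC(=O)[C@@H]1C[C@@H](c2cccc(CC=C(C)C)c2NO)C(=O)N1C(=O)OC(C)(C)C
F5 | step 3 | methyl (S)-2-(Boc-amino)-3-[(S)-1-hydroxy-2-oxo-7-prenylindolin-3-yl]propanoate | COC(=O)[C@@H](NC(=O)OC(C)(C)C)C[C@@H]1C(=O)N(O)c2c(CC=C(C)C)cccc21
F6 | step 2 | methyl (2S,4S)-4-(3-allyl-2-nitrophenyl)-1-Boc-5-oxopyrrolidine-2-carboxylate | COC(=O)[C@@H]1C[C@@H](c2cccc(CC=C)c2[N+](=O)[O-])C(=O)N1C(=O)OC(C)(C)C
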